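## Structural features

The target is a single five-membered carbocycle, a cyclopent-2-en-1-one with C1 as the carbonyl carbon and C2=C3 as the alkene. C4 carries an acetoxy group. C5 is fully substituted and bears a tertiary hydroxyl and a 1-hydroxypentadecyl chain, whose carbinol carbon C1' is bonded to an unbranched tetradecyl group. Three stereocentres stand in a row, C4 (S), C5 (S) and C1' (S); the C4 and C5 oxygens are cis on the ring, so the chain is trans to the acetate. The fragile groups are the γ-acetoxy enone, the β-hydroxy ketone unit C1–C5–C1' (retro-aldol under base) and the three neighbouring oxygens between which an acetyl group can migrate, so late steps must avoid base. The real difficulty is the quaternary carbinol C5, flanked by stereocentres on both sides, together with the need to acylate the C4 oxygen alone. The key step uses the fact that the chain C3–C4–C5–C1', with oxygen on C4 and C5, has the carbon and oxygen pattern of tartaric acid (C3 and C1' being the carboxyl carbons). C1 is then a branch to be attached at C5, and C2 is the link that closes the ring between C1 and C3.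

## Logic of the disconnections

20 ⇒ 19. No skeletal bond is cut; the C1 carbonyl is traced back to the C1 carbinol. The enone is the most reactive group and is therefore unveiled last. In 19 the C1 hydroxyl is the only allylic one, so no protecting group is needed. 19 has neither a Michael acceptor nor a β-hydroxy ketone. The forward step needs an oxidant that leaves the saturated C1' carbinol and the 1,2-diol units untouched and that takes both C1 epimers.

19 ⇒ 18 ⇒ 17 ⇒ 16. The two O–Si bonds (C1, C1'), then the acetyl C–O bond at C4, then the two ketal C–O bonds are cut. In 17 the C4 hydroxyl is the only free hydroxyl that is not tertiary, so the three-hydroxyl problem shrinks to secondary versus tertiary. The demand is that the ketal of 16 leaves while both silyl ethers stay, and that desilylation of 18 does not move the acetate.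

16 ⇒ 15 ⇒ 14. The O–Si bond at C1' and then the C1'–H bond are cut. C1' is the only stereocentre not supplied by the chiral pool, and a ketone lets a chiral catalyst set it. The demand is hydride delivery to one face of a hindered ketone without touching the ring alkene.

14 ⇒ 11 + 12, and 11 ⇒ 10. The C1'–C bond to the chain is cut, then the amide C–N bond. The unfunctionalised C14 chain arrives as a nucleophile (13, made from 12) at a carboxyl carbon that the core already contains. This removes fourteen carbons in one cut. The forward steps need a single addition and acyl substitution next to a quaternary carbon.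

10 ⇒ 9. The C2=C3 bond is cut. The ring becomes an acyclic 1,6-diene in which C2 and C3 are plain vinyl termini. In the forward direction the closure is placed before the ester is elaborated, so that the acyl chemistry and the borane reduction run on a tied-back bicycle free of terminal alkenes. The demand is that the C1 and C3 branches are cis on the dioxolane.

9 ⇒ 8 ⇒ 6 ⇒ 5. The O–Si bond at C1, the C3=CH2 bond and the C3–H bond of the lactol are cut. The lactone carbonyl of 5 is the one carboxyl that has been told apart from the other; reducing and olefinating it gives the second vinyl group and frees the C1 oxygen. The demands are reduction of the lactone and not the ester, and olefination without retro-aldol at C1–C5 or epimerisation at C4.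

5 ⇒ 1 + 2. The C1–C5 bond and the lactone O–C3 bond are cut. This creates the quaternary centre on a C2-symmetric chiral-pool diester whose two α-hydrogens are equivalent, and the stereodefined C3–C4–C5–C1' core comes from one commercial compound. The forward step must go with retention at C5 at low temperature. 1 needs no redesign: methoxide is the best leaving group for the ring closure, and a larger ester would slow it.

1, 2 and 12 are commercial.

## Other disconnections considered

Alternative 1: The cut removes the C5–O and C1'–O bonds and leads back to the (E)-alkylidene cyclopentenone A2. In the forward step OsO4 (octavalent osmium) with TMEDA, hydrogen-bonded to the free C4 hydroxyl, would add to the exocyclic alkene on the face of that hydroxyl and give the chelated osmate ester A1 (hexavalent osmium). In its favour, one suprafacial addition sets two of the three stereocentres, with the relative configuration fixed by the (E) geometry and the face by the directing group. The osmate also masks the C5/C1' diol while C4 is still free, so C4 could be acetylated without any silyl ether or ketal; on this point it is better than the chosen plan. A2 should be reachable in a few steps by condensing an enantiopure hydroxycyclopentenone building block with a C15 aldehyde, so the step economy is also clearly better. Against it, osmium is used stoichiometrically because the diamine osmate does not turn over. The enone alkene C2=C3 is a second, similarly electron-poor site. A2 is a cross-conjugated 4-hydroxy dienone that can dehydrate, racemise at C4 or isomerise at the alkylidene. The robust osmate must finally be cleaved in the presence of a γ-acetoxy enone. The two plans are equal in how predictable the relative configuration is. The chosen plan is better on the source of absolute configuration (C4 and C5 from the chiral pool, no directing effect to rely on), on the stability of its intermediates and on avoiding stoichiometric osmium.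

Alternative 2: The cut is the C1–C2 bond and leads to the 4-alkynal A4, which has the aldehyde on the quaternary C5, a terminal alkyne on C4, the C4 acetate in place and the C5/C1' diol as an acetonide. In the forward step the cationic monovalent rhodium complex [Rh(dppe)]2(BF4)2 would add the formyl C–H bond oxidatively to give an acyl hydride of trivalent rhodium. Acyl and hydrogen are then delivered trans across the alkyne, and the cyclopentenone A3 is released. In its favour, the reaction is catalytic and atom-economic and forms the enone at the final oxidation level, where the chosen plan needs a metathesis and a separate oxidation; on this point it is better. Only a ketal hydrolysis would follow, and the aldehyde has no α-hydrogen to lose. Against it, a terminal alkyne is the less well-behaved substrate for this reaction (vinylidene formation, oligomerisation). A propargylic acetate next to a cationic late metal can ionise or shift. The formyl group is neopentyl-type. Most important, A4 needs a stereocontrolled alkynylation to set C4 next to the quaternary C5, so the hard stereochemical problem moves into the precursor. Both plans close the ring catalytically; the metathesis of an oxygenated 1,6-diene is the more thoroughly established closure. The chosen plan is better on stereochemistry, since C4 and C5 are both inherited. Overall step economy is about equal, with the alternative ahead in the end-game.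

Alternative 3: The cut is the C4–C5 bond and leads to the 6-hydroxypyranone A6, the oxidative ring-expansion product of a furyl carbinol. In the forward step Et3N would open A6 to the (Z)-4-oxo-2-enal A7. Its α-hydroxy ketone enolises toward C5, and the enediolate adds to the aldehyde to give the cis-diol cyclopentenone A5. In its favour, the route is very short, needs no metal in the key step and uses cheap reagents; step economy is clearly better than in the chosen plan. A5 would need only acetylation and desilylation; this end-game is the equal of the chosen plan and is simpler in that the enone is already present. Against it, both ring stereocentres arise in a reversible base-mediated aldol whose only stereochemical information is the silyloxy centre C1'. The absolute configuration of C4 and C5 therefore depends on 1,2-induction of unknown size, with four diastereomers possible. A5 is a base-sensitive β-hydroxy ketone and α-ketol under the conditions that form it, and C1' still needs its own asymmetric step. The chosen plan is better on stereocontrol (C4 and C5 fixed by the chiral pool, C1' by a catalyst); the alternative is better on step count and simplicity. Thermodynamic control could favour the alternative if the target isomer is the most stable one, but that cannot be assumed.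

Key step: step 1

Remark on the chemistry: atom labels C1–C5 and C1' are those of the target throughout. C1 is formed in step 1 as both carbinol epimers, is carried as such (no configuration is written at that carbon in 4–11 and 14–19) and becomes the carbonyl carbon in step 13.

## Route

Step 1
Reactants: 1 dimethyl (4R,5R)-2,2-dimethyl-1,3-dioxolane-4,5-dicarboxylate (dimethyl 2,3-O-isopropylidene-L-tartrate); 2 acrolein (prop-2-enal)
Product: 5 methyl (3aR,6aR)-2,2-dimethyl-6-oxo-4-vinyltetrahydrofuro[3,4-d][1,3]dioxole-3a(4H)-carboxylate (both epimers at the vinyl-bearing carbon), via lithium ester enolate 3 (not isolated), via lithium aldolate 4 (not isolated)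
Conditions: LiN(i-Pr)2 (1.1 equiv), THF, −78 °C, 15 min; 2 (1.5 equiv), −78 °C, then −78 → −20 °C; aq NH4Cl
Reagents that add atoms: none
Why: LiN(i-Pr)2 removes one of the two equivalent α-hydrogens of 1 to give the ester enolate 3, planar at the future C5. Acrolein is attacked at its carbonyl carbon (1,2-addition of a hard lithium enolate at −78 °C), which forms the C1–C5 bond and the aldolate 4. The closest known reaction type is the alkylation and aldol addition of tartrate acetonide enolates, which take the electrophile on the face cis to the neighbouring ester so that the two carboxyl groups stay trans (net retention). On warming, the C1 alkoxide of 4 attacks the ester carbonyl on C4 in a 5-exo-trig acyl substitution, expels methoxide and closes the cis-fused γ-lactone; the geminal ester would need a four-membered ring and is left alone. The quaternary centre C5 is thus controlled by the dioxolane ring and the C4 substituent, and the lactone proofreads it, because only the retention adduct has the alkoxide and the C4 ester on the same face. The C1 carbinol centre forms without control, which does no harm because it is oxidised in step 13. The step needs 1,2- over 1,4-addition and must outrun β-elimination of the ring oxygen from 3; the short enolate lifetime at −78 °C provides for both, and once the aldol has occurred the mixture can be warmed.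

Step 2
Reactants: 5 methyl (3aR,6aR)-2,2-dimethyl-6-oxo-4-vinyltetrahydrofuro[3,4-d][1,3]dioxole-3a(4H)-carboxylate
Product: 6 methyl (3aR,6aR)-6-hydroxy-2,2-dimethyl-4-vinyltetrahydrofuro[3,4-d][1,3]dioxole-3a(4H)-carboxylate (lactol, anomers)
Conditions: i-Bu2AlH (1.15 equiv), CH2Cl2, −78 °C; aq KNaC4H4O6
Reagents that add atoms: none
Why: Partial lactone reduction with i-Bu2AlH: the strained α-alkoxy γ-lactone carbonyl is far more electrophilic and accessible than the methyl ester on the quaternary carbon, and the aluminium hemiacetal is stable at −78 °C, so reduction should stop at the lactol.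

Step 3
Reactants: 6 methyl (3aR,6aR)-6-hydroxy-2,2-dimethyl-4-vinyltetrahydrofuro[3,4-d][1,3]dioxole-3a(4H)-carboxylate
Product: 8 methyl (4R,5S)-5-ethenyl-4-(1-hydroxyprop-2-en-1-yl)-2,2-dimethyl-1,3-dioxolane-4-carboxylate, via ring-opened aldehyde alkoxide 7 (not isolated)
Conditions: Ph3PCH3Br (3.5 equiv), n-BuLi (3.3 equiv), THF, 0 °C; 6, −78 → 0 °C
Reagents that add atoms: methyltriphenylphosphonium bromide, C[P+](c1ccccc1)(c1ccccc1)c1ccccc1.[Br-]
Why: Wittig methylenation of a lactol: the first equivalent of ylide deprotonates 6, the lactolate opens to aldehyde 7 and Ph3P=CH2 traps it. The lithium counter-ion and the low temperature are chosen to hold back retro-aldol cleavage of the β-alkoxide ester and epimerisation of the α-alkoxy aldehyde at C4; the hindered ester is not expected to react with the ylide.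

Step 4
Reactants: 8 methyl (4R,5S)-5-ethenyl-4-(1-hydroxyprop-2-en-1-yl)-2,2-dimethyl-1,3-dioxolane-4-carboxylate
Product: 9 methyl (4S,5S)-4-{1-[(tert-butyldimethylsilyl)oxy]prop-2-en-1-yl}-5-ethenyl-2,2-dimethyl-1,3-dioxolane-4-carboxylate
Conditions: TBSOTf (1.3 equiv), 2,6-lutidine (2 equiv), CH2Cl2, −78 → 0 °C
Reagents that add atoms: tert-butyldimethylsilyl trifluoromethanesulfonate, CC(C)(C)[Si](C)(C)OS(=O)(=O)C(F)(F)F
Why: Silylation of a hindered secondary allylic alcohol with a silyl triflate under lutidine buffering; no alkoxide is formed, so the retro-aldol path of the β-hydroxy ester stays closed and the ketal is untouched.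

Step 5
Reactants: 9 methyl (4S,5S)-4-{1-[(tert-butyldimethylsilyl)oxy]prop-2-en-1-yl}-5-ethenyl-2,2-dimethyl-1,3-dioxolane-4-carboxylate
Product: 10 methyl (3aS,6aS)-4-[(tert-butyldimethylsilyl)oxy]-2,2-dimethyl-4,6a-dihydro-3aH-cyclopenta[d][1,3]dioxole-3a-carboxylate
Conditions: second-generation Grubbs catalyst RuCl2(=CHPh)(H2IMes)(PCy3) (5 mol %), CH2Cl2 (0.01 M), 40 °C
Reagents that add atoms: none
Why: Ring-closing metathesis of a 1,6-diene: the two vinyl groups are cis on the dioxolane as a consequence of the lactone in 5, so the C2=C3 bond should close the cis-fused cyclopentene with loss of ethene. Closing the ring here removes the terminal alkenes before the borane step and ties C1 and C4 back from the ester.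

Step 6
Reactants: 10 methyl (3aS,6aS)-4-[(tert-butyldimethylsilyl)oxy]-2,2-dimethyl-4,6a-dihydro-3aH-cyclopenta[d][1,3]dioxole-3a-carboxylate
Product: 11 (3aS,6aS)-4-[(tert-butyldimethylsilyl)oxy]-N-methoxy-N,2,2-trimethyl-4,6a-dihydro-3aH-cyclopenta[d][1,3]dioxole-3a-carboxamide
Conditions: MeNH(OMe)·HCl (4 equiv), i-PrMgCl (8 equiv), THF, −20 °C → rt
Reagents that add atoms: N,O-dimethylhydroxylamine hydrochloride, CNOC.Cl
Why: Weinreb amide synthesis from an ester with the magnesium amide Me(MeO)NMgCl; the ester sits on the convex face of the cis-fused bicycle, which should leave its carbonyl open to the nucleophile despite the quaternary carbon.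

Step 7
Reactants: 11 (3aS,6aS)-4-[(tert-butyldimethylsilyl)oxy]-N-methoxy-N,2,2-trimethyl-4,6a-dihydro-3aH-cyclopenta[d][1,3]dioxole-3a-carboxamide; 12 1-bromotetradecane
Product: 14 1-[(3aS,6aS)-4-[(tert-butyldimethylsilyl)oxy]-2,2-dimethyl-4,6a-dihydro-3aH-cyclopenta[d][1,3]dioxol-3a-yl]pentadecan-1-one, via tetradecylmagnesium bromide 13 (not isolated)
Conditions: 12, Mg, THF, 50 °C; then 11, THF, 0 °C → rt; aq NH4Cl
Reagents that add atoms: none
Why: Grignard addition to a Weinreb amide: the N-methoxy magnesium chelate of the tetrahedral adduct persists until work-up, so one tetradecyl group is delivered and the ketone appears only on quenching.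

Step 8
Reactants: 14 1-[(3aS,6aS)-4-[(tert-butyldimethylsilyl)oxy]-2,2-dimethyl-4,6a-dihydro-3aH-cyclopenta[d][1,3]dioxol-3a-yl]pentadecan-1-one
Product: 15 (1S)-1-[(3aS,6aS)-4-[(tert-butyldimethylsilyl)oxy]-2,2-dimethyl-4,6a-dihydro-3aH-cyclopenta[d][1,3]dioxol-3a-yl]pentadecan-1-ol
Conditions: (R)-1-methyl-3,3-diphenyltetrahydro-1H,3H-pyrrolo[1,2-c][1,3,2]oxazaborole [(R)-Me-CBS] (0.5 equiv), catecholborane (2 equiv), toluene, −78 → −40 °C
Reagents that add atoms: none
Why: Corey–Bakshi–Shibata reduction: the oxazaborolidine binds the ketone with the fully substituted ring-fusion carbon as the large group and the chain methylene as the small one. The (R)-catalyst then delivers hydride to the face that gives the (1'S)-carbinol, the mirror image of the known (S)-catalyst/tert-alkyl methyl ketone → (R) relationship. Catecholborane is chosen because it does not hydroborate the ring alkene at low temperature.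

Step 9
Reactants: 15 (1S)-1-[(3aS,6aS)-4-[(tert-butyldimethylsilyl)oxy]-2,2-dimethyl-4,6a-dihydro-3aH-cyclopenta[d][1,3]dioxol-3a-yl]pentadecan-1-ol
Product: 16 (3aR,6aS)-4-[(tert-butyldimethylsilyl)oxy]-3a-{(1S)-1-[(tert-butyldimethylsilyl)oxy]pentadecyl}-2,2-dimethyl-4,6a-dihydro-3aH-cyclopenta[d][1,3]dioxole
Conditions: TBSOTf (2 equiv), 2,6-lutidine (3 equiv), CH2Cl2, 0 °C → rt
Reagents that add atoms: tert-butyldimethylsilyl trifluoromethanesulfonate, CC(C)(C)[Si](C)(C)OS(=O)(=O)C(F)(F)F
Why: Silyl triflate with lutidine silylates even neopentyl-type secondary alcohols; no alkoxide is generated, so the C1 silyl group cannot migrate.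

Step 10
Reactants: 16 (3aR,6aS)-4-[(tert-butyldimethylsilyl)oxy]-3a-{(1S)-1-[(tert-butyldimethylsilyl)oxy]pentadecyl}-2,2-dimethyl-4,6a-dihydro-3aH-cyclopenta[d][1,3]dioxole
Product: 17 (1R,2S)-5-[(tert-butyldimethylsilyl)oxy]-1-{(1S)-1-[(tert-butyldimethylsilyl)oxy]pentadecyl}cyclopent-3-ene-1,2-diol
Conditions: EtSH (10 equiv), Zn(OTf)2 (2 equiv), NaHCO3, CH2Cl2, 0 °C → rt
Reagents that add atoms: none
Why: Lewis-acid-mediated transthioketalisation: Zn(OTf)2 activates the isopropylidene ketal and ethanethiol carries the acetone unit away as its dithioketal. These buffered, non-protic conditions are ones that secondary silyl ethers and the allylic C–O bonds should tolerate; no enone is present yet, so the thiol has no Michael acceptor.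

Step 11
Reactants: 17 (1R,2S)-5-[(tert-butyldimethylsilyl)oxy]-1-{(1S)-1-[(tert-butyldimethylsilyl)oxy]pentadecyl}cyclopent-3-ene-1,2-diol
Product: 18 (1S,5R)-4-[(tert-butyldimethylsilyl)oxy]-5-{(1S)-1-[(tert-butyldimethylsilyl)oxy]pentadecyl}-5-hydroxycyclopent-2-en-1-yl acetate
Conditions: Ac2O (1.5 equiv), pyridine, DMAP (0.1 equiv), CH2Cl2, 0 °C → rt
Reagents that add atoms: acetic anhydride, CC(=O)OC(C)=O
Why: DMAP-catalysed acylation; the only competitor is the tertiary C5 hydroxyl, flanked by three substituted carbons, which is not acylated under these conditions, so the acetate should go to C4 alone.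

Step 12
Reactants: 18 (1S,5R)-4-[(tert-butyldimethylsilyl)oxy]-5-{(1S)-1-[(tert-butyldimethylsilyl)oxy]pentadecyl}-5-hydroxycyclopent-2-en-1-yl acetate
Product: 19 (1S,5R)-4,5-dihydroxy-5-[(1S)-1-hydroxypentadecyl]cyclopent-2-en-1-yl acetate
Conditions: HF·pyridine, pyridine, THF, 0 °C → rt
Reagents that add atoms: none
Why: Fluoride-mediated cleavage of both silyl ethers in a buffered acidic medium, which avoids the base-induced acetyl migration among the neighbouring hydroxyls; the hindered C1' ether sets the reaction time.

Step 13
Reactants: 19 (1S,5R)-4,5-dihydroxy-5-[(1S)-1-hydroxypentadecyl]cyclopent-2-en-1-yl acetate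
Product: 20 (1S,5S)-5-hydroxy-5-[(1S)-1-hydroxypentadecyl]-4-oxocyclopent-2-en-1-yl acetate (target)
Conditions: MnO2 (activated, 15 equiv), CH2Cl2, rt
Reagents that add atoms: none
Why: Allylic oxidation with MnO2: of the three free hydroxyls only the C1 one is allylic, the tertiary and the saturated secondary ones are not oxidised by this reagent, and both C1 epimers converge on the enone. The neutral medium avoids retro-aldol cleavage of the C5–C1' bond and acetate migration in the product.

## Compound list

1 | dimethyl (4R,5R)-2,2-dimethyl-1,3-dioxolane-4,5-dicarboxylate | COC(=O)[C@@H]1OC(C)(C)O[C@H]1C(=O)OC | starting material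
2 | acrolein (prop-2-enal) | C=CC=O | starting material
3 | lithium enolate of 1, methyl (5R)-4-[(lithiooxy)(methoxy)methylidene]-2,2-dimethyl-1,3-dioxolane-5-carboxylate | COC(=O)[C@@H]1OC(C)(C)OC1=C(OC)O[Li] | intermediate
4 | dimethyl (4R,5R)-4-[1-(lithiooxy)prop-2-en-1-yl]-2,2-dimethyl-1,3-dioxolane-4,5-dicarboxylate | COC(=O)[C@@H]1OC(C)(C)O[C@]1(C(=O)OC)C(O[Li])C=C | intermediate
5 | methyl (3aR,6aR)-2,2-dimethyl-6-oxo-4-vinyltetrahydrofuro[3,4-d][1,3]dioxole-3a(4H)-carboxylate | C=CC1OC(=O)[C@@H]2OC(C)(C)O[C@]12C(=O)OC | intermediate
6 | methyl (3aR,6aR)-6-hydroxy-2,2-dimethyl-4-vinyltetrahydrofuro[3,4-d][1,3]dioxole-3a(4H)-carboxylate | C=CC1OC(O)[C@@H]2OC(C)(C)O[C@]12C(=O)OC | intermediate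
7 | methyl (4R,5R)-5-formyl-4-[1-(lithiooxy)prop-2-en-1-yl]-2,2-dimethyl-1,3-dioxolane-4-carboxylate | O=C[C@@H]1OC(C)(C)O[C@]1(C(=O)OC)C(O[Li])C=C | intermediate
8 | methyl (4R,5S)-5-ethenyl-4-(1-hydroxyprop-2-en-1-yl)-2,2-dimethyl-1,3-dioxolane-4-carboxylate | C=C[C@@H]1OC(C)(C)O[C@]1(C(=O)OC)C(O)C=C | intermediate
9 | methyl (4S,5S)-4-{1-[(tert-butyldimethylsilyl)oxy]prop-2-en-1-yl}-5-ethenyl-2,2-dimethyl-1,3-dioxolane-4-carboxylate | C=C[C@@H]1OC(C)(C)O[C@]1(C(=O)OC)C(O[Si](C)(C)C(C)(C)C)C=C | intermediate
10 | methyl (3aS,6aS)-4-[(tert-butyldimethylsilyl)oxy]-2,2-dimethyl-4,6a-dihydro-3aH-cyclopenta[d][1,3]dioxole-3a-carboxylate | COC(=O)[C@@]1(O2)C(O[Si](C)(C)C(C)(C)C)C=C[C@@H]1OC2(C)C | intermediate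
11 | (3aS,6aS)-4-[(tert-butyldimethylsilyl)oxy]-N-methoxy-N,2,2-trimethyl-4,6a-dihydro-3aH-cyclopenta[d][1,3]dioxole-3a-carboxamide | CON(C)C(=O)[C@@]1(O2)C(O[Si](C)(C)C(C)(C)C)C=C[C@@H]1OC2(C)C | intermediate
12 | 1-bromotetradecane | CCCCCCCCCCCCCCBr | starting material
13 | tetradecylmagnesium bromide | CCCCCCCCCCCCCC[Mg]Br | intermediate
14 | 1-[(3aS,6aS)-4-[(tert-butyldimethylsilyl)oxy]-2,2-dimethyl-4,6a-dihydro-3aH-cyclopenta[d][1,3]dioxol-3a-yl]pentadecan-1-one | CCCCCCCCCCCCCCC(=O)[C@@]1(O2)C(O[Si](C)(C)C(C)(C)C)C=C[C@@H]1OC2(C)C | intermediate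
15 | (1S)-1-[(3aS,6aS)-4-[(tert-butyldimethylsilyl)oxy]-2,2-dimethyl-4,6a-dihydro-3aH-cyclopenta[d][1,3]dioxol-3a-yl]pentadecan-1-ol | CCCCCCCCCCCCCC[C@H](O)[C@@]1(O2)C(O[Si](C)(C)C(C)(C)C)C=C[C@@H]1OC2(C)C | intermediate
16 | (3aR,6aS)-4-[(tert-butyldimethylsilyl)oxy]-3a-{(1S)-1-[(tert-butyldimethylsilyl)oxy]pentadecyl}-2,2-dimethyl-4,6a-dihydro-3aH-cyclopenta[d][1,3]dioxole | CCCCCCCCCCCCCC[C@H](O[Si](C)(C)C(C)(C)C)[C@@]1(O2)C(O[Si](C)(C)C(C)(C)C)C=C[C@@H]1OC2(C)C | intermediate
17 | (1R,2S)-5-[(tert-butyldimethylsilyl)oxy]-1-{(1S)-1-[(tert-butyldimethylsilyl)oxy]pentadecyl}cyclopent-3-ene-1,2-diol | CCCCCCCCCCCCCC[C@H](O[Si](C)(C)C(C)(C)C)[C@@]1(O)C(O[Si](C)(C)C(C)(C)C)C=C[C@@H]1O | intermediate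
18 | (1S,5R)-4-[(tert-butyldimethylsilyl)oxy]-5-{(1S)-1-[(tert-butyldimethylsilyl)oxy]pentadecyl}-5-hydroxycyclopent-2-en-1-yl acetate | CCCCCCCCCCCCCC[C@H](O[Si](C)(C)C(C)(C)C)[C@@]1(O)C(O[Si](C)(C)C(C)(C)C)C=C[C@@H]1OC(C)=O | intermediate
19 | (1S,5R)-4,5-dihydroxy-5-[(1S)-1-hydroxypentadecyl]cyclopent-2-en-1-yl acetate | CCCCCCCCCCCCCC[C@H](O)[C@@]1(O)C(O)C=C[C@@H]1OC(C)=O | intermediate
20 | (1S,5S)-5-hydroxy-5-[(1S)-1-hydroxypentadecyl]-4-oxocyclopent-2-en-1-yl acetate | CCCCCCCCCCCCCC[C@H](O)[C@@]1(O)C(=O)C=C[C@@H]1OC(C)=O | target

## Step count and least certain steps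

Total step count: 13. Longest linear sequence: 13 steps (1 → 20); 13 is made and used inside step 7.

Step 1 (key step). The most likely failure is loss of the enolate by β-elimination of the ring oxygen before it meets the aldehyde, together with conjugate addition to acrolein or its anionic oligomerisation once methoxide is released; incomplete ring closure would leave open hydroxy diester. Fallback: the same enolate of 1 is combined with a saturated, non-polymerising acrolein surrogate, 3-(phenylselanyl)propanal F1 (from 2 and PhSeH), to give the selenide lactone methyl (3aR,6aR)-2,2-dimethyl-6-oxo-4-[2-(phenylselanyl)ethyl]tetrahydrofuro[3,4-d][1,3]dioxole-3a(4H)-carboxylate F2. Oxidation with H2O2 and syn-elimination of the selenoxide at room temperature then unmask the vinyl group. The fallback sets out from 1 and returns at 5.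

Step 3. The alkoxide set free when the lactol opens is β to the ester, so retro-aldol cleavage of the C1–C5 bond can compete with olefination, and the transient α-alkoxy aldehyde can epimerise at C4; over-reduction in step 2 would feed the same problem. Fallback: the lactone of 5 is opened with Me2AlN(OMe)Me to the hydroxy amide methyl (4R,5R)-4-(1-hydroxyprop-2-en-1-yl)-5-[methoxy(methyl)carbamoyl]-2,2-dimethyl-1,3-dioxolane-4-carboxylate F3. The C1 hydroxyl is silylated (TBSOTf, 2,6-lutidine) to methyl (4S,5R)-4-{1-[(tert-butyldimethylsilyl)oxy]prop-2-en-1-yl}-5-[methoxy(methyl)carbamoyl]-2,2-dimethyl-1,3-dioxolane-4-carboxylate F4. The amide is reduced with i-Bu2AlH at −78 °C, in preference to the hindered ester, to methyl (4S,5R)-4-{1-[(tert-butyldimethylsilyl)oxy]prop-2-en-1-yl}-5-formyl-2,2-dimethyl-1,3-dioxolane-4-carboxylate F5. This aldehyde is methylenated with Ph3P=CH2 with no free alkoxide present. The fallback sets out from 5 and returns at 9.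

Step 6. Acyl substitution at an ester on a fully substituted carbon may be slow, so conversion could stall or the excess magnesium amide could attack elsewhere. Fallback: 10 is saponified (LiOH, THF/MeOH/H2O, 50 °C) to (3aS,6aS)-4-[(tert-butyldimethylsilyl)oxy]-2,2-dimethyl-4,6a-dihydro-3aH-cyclopenta[d][1,3]dioxole-3a-carboxylic acid F6. Its lithium carboxylate is treated with tetradecyllithium (from 12 and t-BuLi, 2.2 equiv, Et2O, −78 → 0 °C); the geminal dilithium alkoxide collapses to the ketone only on work-up. The fallback sets out from 10 and returns at 14.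

Step 8. Facial selectivity may be poor if the intrinsic preference of the bicyclic ketone opposes the catalyst, or if the hindered ketone reacts so slowly that uncatalysed reduction competes. Fallback: 11 is reduced with i-Bu2AlH (THF, −78 °C) to (3aS,6aS)-4-[(tert-butyldimethylsilyl)oxy]-2,2-dimethyl-4,6a-dihydro-3aH-cyclopenta[d][1,3]dioxole-3a-carbaldehyde F7. The reagent 13 is then added in the presence of MgBr2·OEt2 (CH2Cl2, −78 °C) under chelation between the formyl oxygen and the ring-fusion oxygen. The chain now enters as the nucleophile where hydride entered before, so attack on the same carbonyl face gives the opposite C1' epimer; a substrate bias that works against the hydride route should work for this one. The fallback sets out from 11 and returns at 15.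

Step 10. Ketal exchange at the crowded, fully substituted ketal oxygen may stall, or the allylic silyl ether may be lost, which would expose the C1 hydroxyl before C4 is acetylated. Fallback: the order of events is changed so that aqueous acid meets only one, neopentyl-type silyl ether.
- 15 is desilylated (Bu4NF, THF) to (3aR,6aS)-3a-[(1S)-1-hydroxypentadecyl]-2,2-dimethyl-4,6a-dihydro-3aH-cyclopenta[d][1,3]dioxol-4-ol F8.
- MnO2 oxidises the allylic hydroxyl alone to (3aS,6aS)-3a-[(1S)-1-hydroxypentadecyl]-2,2-dimethyl-3a,6a-dihydro-4H-cyclopenta[d][1,3]dioxol-4-one F9.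
- TBSOTf/2,6-lutidine gives (3aR,6aS)-3a-{(1S)-1-[(tert-butyldimethylsilyl)oxy]pentadecyl}-2,2-dimethyl-3a,6a-dihydro-4H-cyclopenta[d][1,3]dioxol-4-one F10.
- CF3CO2H/H2O at 0 °C removes the ketal to give (4S,5R)-5-{(1S)-1-[(tert-butyldimethylsilyl)oxy]pentadecyl}-4,5-dihydroxycyclopent-2-en-1-one F11 (the same structure as A5).
- Ac2O/pyridine gives (1S,5R)-5-{(1S)-1-[(tert-butyldimethylsilyl)oxy]pentadecyl}-5-hydroxy-4-oxocyclopent-2-en-1-yl acetate F12.
- HF·pyridine removes the last silyl group.

The fallback sets out from 15 and returns at 20.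

## Further compounds

F1 | step 1 | 3-(phenylselanyl)propanal | O=CCC[Se]c1ccccc1
F2 | step 1 | methyl (3aR,6aR)-2,2-dimethyl-6-oxo-4-[2-(phenylselanyl)ethyl]tetrahydrofuro[3,4-d][1,3]dioxole-3a(4H)-carboxylate | c3ccccc3[Se]CCC1OC(=O)[C@@H]2OC(C)(C)O[C@]12C(=O)OC
F3 | step 3 | methyl (4R,5R)-4-(1-hydroxyprop-2-en-1-yl)-5-[methoxy(methyl)carbamoyl]-2,2-dimethyl-1,3-dioxolane-4-carboxylate | CON(C)C(=O)[C@@H]1OC(C)(C)O[C@]1(C(=O)OC)C(O)C=C
F4 | step 3 | methyl (4S,5R)-4-{1-[(tert-butyldimethylsilyl)oxy]prop-2-en-1-yl}-5-[methoxy(methyl)carbamoyl]-2,2-dimethyl-1,3-dioxolane-4-carboxylate | CON(C)C(=O)[C@@H]1OC(C)(C)O[C@]1(C(=O)OC)C(O[Si](C)(C)C(C)(C)C)C=C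
F5 | step 3 | methyl (4S,5R)-4-{1-[(tert-butyldimethylsilyl)oxy]prop-2-en-1-yl}-5-formyl-2,2-dimethyl-1,3-dioxolane-4-carboxylate | O=C[C@@H]1OC(C)(C)O[C@]1(C(=O)OC)C(O[Si](C)(C)C(C)(C)C)C=C
F6 | step 6 | (3aS,6aS)-4-[(tert-butyldimethylsilyl)oxy]-2,2-dimethyl-4,6a-dihydro-3aH-cyclopenta[d][1,3]dioxole-3a-carboxylic acid | OC(=O)[C@@]1(O2)C(O[Si](C)(C)C(C)(C)C)C=C[C@@H]1OC2(C)C
F7 | step 8 | (3aS,6aS)-4-[(tert-butyldimethylsilyl)oxy]-2,2-dimethyl-4,6a-dihydro-3aH-cyclopenta[d][1,3]dioxole-3a-carbaldehyde | O=C[C@@]1(O2)C(O[Si](C)(C)C(C)(C)C)C=C[C@@H]1OC2(C)C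
F8 | step 10 | (3aR,6aS)-3a-[(1S)-1-hydroxypentadecyl]-2,2-dimethyl-4,6a-dihydro-3aH-cyclopenta[d][1,3]dioxol-4-ol | CCCCCCCCCCCCCC[C@H](O)[C@@]1(O2)C(O)C=C[C@@H]1OC2(C)C
F9 | step 10 | (3aS,6aS)-3a-[(1S)-1-hydroxypentadecyl]-2,2-dimethyl-3a,6a-dihydro-4H-cyclopenta[d][1,3]dioxol-4-one | CCCCCCCCCCCCCC[C@H](O)[C@@]1(O2)C(=O)C=C[C@@H]1OC2(C)C
F10 | step 10 | (3aR,6aS)-3a-{(1S)-1-[(tert-butyldimethylsilyl)oxy]pentadecyl}-2,2-dimethyl-3a,6a-dihydro-4H-cyclopenta[d][1,3]dioxol-4-one | CCCCCCCCCCCCCC[C@H](O[Si](C)(C)C(C)(C)C)[C@@]1(O2)C(=O)C=C[C@@H]1OC2(C)C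
F11 | step 10 | (4S,5R)-5-{(1S)-1-[(tert-butyldimethylsilyl)oxy]pentadecyl}-4,5-dihydroxycyclopent-2-en-1-one | CCCCCCCCCCCCCC[C@H](O[Si](C)(C)C(C)(C)C)[C@@]1(O)C(=O)C=C[C@@H]1O
F12 | step 10 | (1S,5R)-5-{(1S)-1-[(tert-butyldimethylsilyl)oxy]pentadecyl}-5-hydroxy-4-oxocyclopent-2-en-1-yl acetate | CCCCCCCCCCCCCC[C@H](O[Si](C)(C)C(C)(C)C)[C@@]1(O)C(=O)C=C[C@@H]1OC(C)=O
A1 | alternative 1 | cyclic osmate ester (hexavalent osmium, diamine ligand not drawn) across the C5 and C1' oxygens of (4S,5S)-4,5-dihydroxy-5-[(1S)-1-hydroxypentadecyl]cyclopent-2-en-1-one | CCCCCCCCCCCCCC[C@@H]2O[Os](=O)(=O)O[C@@]21C(=O)C=C[C@@H]1O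
A2 | alternative 1 | (4S,5E)-4-hydroxy-5-pentadecylidenecyclopent-2-en-1-one | O=C1C=C[C@H](O)/C1=C\CCCCCCCCCCCCCC
A3 | alternative 2 | 9-acetoxy-2,2-dimethyl-4-tetradecyl-1,3-dioxaspiro[4.4]non-7-en-6-one, configured as the target at C4, C5 and C1' | CCCCCCCCCCCCCC[C@@H]2OC(C)(C)O[C@@]21C(=O)C=C[C@@H]1OC(C)=O
A4 | alternative 2 | 1-(4-formyl-2,2-dimethyl-5-tetradecyl-1,3-dioxolan-4-yl)prop-2-yn-1-yl acetate, configured as the target at C4, C5 and C1' | CCCCCCCCCCCCCC[C@@H]1OC(C)(C)O[C@]1(C=O)[C@@H](OC(C)=O)C#C
A5 | alternative 3 | (4S,5R)-5-{(1S)-1-[(tert-butyldimethylsilyl)oxy]pentadecyl}-4,5-dihydroxycyclopent-2-en-1-one | CCCCCCCCCCCCCC[C@H](O[Si](C)(C)C(C)(C)C)[C@@]1(O)C(=O)C=C[C@@H]1O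
A6 | alternative 3 | 6-hydroxy-2-{(1S)-1-[(tert-butyldimethylsilyl)oxy]pentadecyl}-2H-pyran-3(6H)-one | CCCCCCCCCCCCCC[C@H](O[Si](C)(C)C(C)(C)C)C1OC(O)C=CC1=O
A7 | alternative 3 | (2Z,6S)-6-[(tert-butyldimethylsilyl)oxy]-5-hydroxy-4-oxoicos-2-enal | CCCCCCCCCCCCCC[C@H](O[Si](C)(C)C(C)(C)C)C(O)C(=O)/C=C\C=O
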